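Ring B, the phenol ring, is built onto a finished ring A, so no two arenes are coupled. In ring B, the triad C1'(O-aryl)–C2'(OH)–C3' is the three-carbon chain of an aryloxyacetone. C4'–C5'(Br)–C6' is 2-bromomalonaldehyde, whose bromine ends up para to the hydroxyl. One double aldol condensation forms C1'=C6' and C3'=C4', closes ring B and aromatises it to a 4-bromophenol. The precursor is 1-(2,4-dibromo-6-methoxyphenoxy)propan-2-one, a methyl ketone that carries the complete ring A on its alpha oxygen. A last ortho-bromination at C3' then gives the target.

Key step: step 3

Remark on labels: ring A is the methoxylated ring (C1 ether oxygen, C2 and C4 bromine, C6 methoxy); ring B is the phenol ring (C1' ether oxygen, C2' hydroxyl, C3' and C5' bromine); the target has no stereocentre.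

Remark on the chemistry: untemplated bromination of a guaiacol-type phenol can also go para to the alkoxy or aryloxy oxygen, so both brominations use amine-directed ortho delivery on para-blocked phenols and the route starts from commercial 4-bromo-2-methoxyphenol; 2-bromomalonaldehyde is taken as a purchased reagent.

Step 1
Reactants: 1 4-bromo-2-methoxyphenol
Product: 2 2,4-dibromo-6-methoxyphenol
Conditions: NBS (1.05 equiv), i-Pr2NH (10 mol %), CH2Cl2, 0 °C to rt
Reagents that add atoms: N-bromosuccinimide, O=C1CCC(=O)N1Br
Why: Amine-mediated ortho-bromination (electrophilic aromatic substitution), in which the N-bromoamine formed from NBS and i-Pr2NH is delivered by hydrogen bonding to the phenol OH, so bromine should enter the one free position ortho to OH (para is blocked) and not the position para to the methoxy group.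

Step 2
Reactants: 2 2,4-dibromo-6-methoxyphenol; 3 chloroacetone
Product: 4 1-(2,4-dibromo-6-methoxyphenoxy)propan-2-one
Conditions: K2CO3 (1.5 equiv), KI (0.1 equiv), acetone, 56 °C
Reagents that add atoms: none
Why: Williamson ether synthesis (SN2) with Finkelstein activation of the alpha-chloroketone by KI; the acidic dibromophenol is fully deprotonated by K2CO3 and, with both ortho positions substituted, only O-alkylation is open.

Step 3
Reactants: 4 1-(2,4-dibromo-6-methoxyphenoxy)propan-2-one; 5 2-bromomalonaldehyde
Product: 8 4-bromo-2-(2,4-dibromo-6-methoxyphenoxy)phenol, via open-chain keto enal 6 (not isolated), via cyclohexadienone tautomer 7 (not isolated)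
Conditions: pyrrolidine (0.5 equiv), AcOH (1 equiv), EtOH, rt to 78 °C
Reagents that add atoms: none
Why: Pyrrolidinium acetate converts dialdehyde 5 into its electrophilic enaminal/iminium form and ketone 4 into its enamine or enol, so a Knoevenagel-type aldol condensation at the aryloxy-bearing alpha carbon (C1') gives open-chain 6 (C1'=C6'), and the methyl carbon (C3') then attacks the remaining formyl carbon (C4') and loses water to give dienone 7, which tautomerises irreversibly to phenol 8. The closest known reaction type is the [3+3] phenol synthesis from ketones with two enolisable alpha carbons and 2-substituted malonaldehydes (nitro or halo) or their vinamidinium salts; amine/acid activation is chosen because the bare enolate of a halomalonaldehyde is a poor electrophile under alkaline conditions. Ring B closes by a 6-(enolendo)-exo-trig intramolecular aldol, for which the C1'=C6' geometry can equilibrate through the vinylogous enol of 6. No stereocentre remains, since the sp3 carbon C5' of racemic 7 is lost on aromatisation. The constitution is secured by the substrates themselves: the two formyl groups of 5 are equivalent and both alpha carbons of 4 must be used, so either order of bond formation puts OH between C–OAr and CH with bromine para to it. Cross-condensation should win over ketone self-condensation through the higher electrophilicity of the activated dialdehyde and through aromatisation as the irreversible sink, while the aryl bromides and both ethers are inert to the buffer.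

Step 4
Reactants: 8 4-bromo-2-(2,4-dibromo-6-methoxyphenoxy)phenol
Product: 9 2,4-dibromo-6-(2,4-dibromo-6-methoxyphenoxy)phenol
Conditions: NBS (1.0 equiv), i-Pr2NH (10 mol %), CH2Cl2, 0 °C to rt
Reagents that add atoms: N-bromosuccinimide, O=C1CCC(=O)N1Br
Why: Amine-mediated ortho-bromination (electrophilic aromatic substitution) of a phenol whose para position (C5') and one ortho position (C1') are occupied, so hydrogen-bond delivery should place bromine at C3' in preference to C4' (para to the ether oxygen) and to the doubly bromine-deactivated ring A.

Compound list
1 | 4-bromo-2-methoxyphenol | COc1cc(Br)ccc1O | starting material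
2 | 2,4-dibromo-6-methoxyphenol | COc1cc(Br)cc(Br)c1O | intermediate
3 | chloroacetone (1-chloropropan-2-one) | CC(=O)CCl | starting material
4 | 1-(2,4-dibromo-6-methoxyphenoxy)propan-2-one | COc1cc(Br)cc(Br)c1OCC(C)=O | intermediate
5 | 2-bromomalonaldehyde (2-bromopropanedial) | O=CC(Br)C=O | starting material
6 | 2-bromo-4-(2,4-dibromo-6-methoxyphenoxy)-5-oxohex-3-enal (alkene geometry not fixed, racemic, not isolated) | COc1cc(Br)cc(Br)c1OC(=CC(Br)C=O)C(C)=O | intermediate
7 | 4-bromo-2-(2,4-dibromo-6-methoxyphenoxy)cyclohexa-2,5-dien-1-one (racemic, not isolated) | COc1cc(Br)cc(Br)c1OC1=CC(Br)C=CC1=O | intermediate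
8 | 4-bromo-2-(2,4-dibromo-6-methoxyphenoxy)phenol | COc1cc(Br)cc(Br)c1Oc1cc(Br)ccc1O | intermediate
9 | 2,4-dibromo-6-(2,4-dibromo-6-methoxyphenoxy)phenol | COc1cc(Br)cc(Br)c1Oc1cc(Br)cc(Br)c1O | target

Total step count: 4
Longest linear sequence: 4 steps (1 → 2 → 4 → 8 → 9)

Steps most likely to fail

1. Step 3. The sequence may stall after the first condensation, or the dialdehyde may be used up by self-condensation or by loss of its bromide to the amine before the ketone is engaged. The fallback is a nucleophilic aromatic substitution followed by Baeyer–Villiger oxidation; it sets out from compound 2 and comes back to the route at compound 8. Phenol 2 and 4-bromo-2-fluorobenzaldehyde (K2CO3, DMAc, 120 °C) should react at the fluorine-bearing carbon, activated by the ortho formyl group, to give 4-bromo-2-(2,4-dibromo-6-methoxyphenoxy)benzaldehyde F1. Baeyer–Villiger oxidation (mCPBA, CH2Cl2, rt), with aryl migration helped by the ortho aryloxy donor, should give 4-bromo-2-(2,4-dibromo-6-methoxyphenoxy)phenyl formate F2. Methanolysis (catalytic K2CO3, MeOH, rt) then releases 8, and step 4 follows unchanged.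

2. Step 4. Bromine may enter C4' para to the ether oxygen, or a second bromination may reach ring A. The fallback brings both ring B bromines in with a building block; it sets out from compound 2 and comes back to the route at compound 9. Phenol 2 and 2,4-dibromo-6-fluorobenzaldehyde (K2CO3, DMAc, 120 °C) should give 2,4-dibromo-6-(2,4-dibromo-6-methoxyphenoxy)benzaldehyde F3 by displacement of fluoride. Baeyer–Villiger oxidation (mCPBA, CH2Cl2, rt) should give 2,4-dibromo-6-(2,4-dibromo-6-methoxyphenoxy)phenyl formate F4. Methanolysis (catalytic K2CO3, MeOH, rt) then gives 9 directly.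

3. Step 2. O-alkylation of the hindered, weakly nucleophilic phenoxide may be slow while chloroacetone is consumed by base-induced self-condensation. The fallback masks the ketone as a base-stable alkene; it sets out from compound 2 and comes back to the route at compound 4. Phenol 2 is alkylated with 3-chloro-2-methylprop-1-ene (K2CO3, catalytic NaI, DMF, 70 °C) to give 1,5-dibromo-3-methoxy-2-[(2-methylprop-2-en-1-yl)oxy]benzene F5. Ozonolysis (O3, CH2Cl2/MeOH, −78 °C; then Me2S) cleaves the 1,1-disubstituted alkene to ketone 4.

Further compounds
F1 | step 3 | 4-bromo-2-(2,4-dibromo-6-methoxyphenoxy)benzaldehyde | COc1cc(Br)cc(Br)c1Oc1cc(Br)ccc1C=O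
F2 | step 3 | 4-bromo-2-(2,4-dibromo-6-methoxyphenoxy)phenyl formate | COc1cc(Br)cc(Br)c1Oc1cc(Br)ccc1OC=O
F3 | step 4 | 2,4-dibromo-6-(2,4-dibromo-6-methoxyphenoxy)benzaldehyde | COc1cc(Br)cc(Br)c1Oc1cc(Br)cc(Br)c1C=O
F4 | step 4 | 2,4-dibromo-6-(2,4-dibromo-6-methoxyphenoxy)phenyl formate | COc1cc(Br)cc(Br)c1Oc1cc(Br)cc(Br)c1OC=O
F5 | step 2 | 1,5-dibromo-3-methoxy-2-[(2-methylprop-2-en-1-yl)oxy]benzene | COc1cc(Br)cc(Br)c1OCC(C)=C
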